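(Readings and results were computed with constants of no real substance, and the scatter is random.)

J reads 19.3% of the E charged at the end of Thursday's run, against 20.2% at its first sample.

| setting | Saturday's | Wednesday's | Thursday's | flask |
|---|---|---|---|---|
| E | 0.10 M | 0.10 M | 0.050 M | 0.10 M |
| L | 0.10 M (in portions, 2) | 0.10 M (in portions, 2) | 0.10 M (in portions, 2) | 0.100 M (in portions, 2) |
| Q | 0.050 M | 0.20 M | 0.10 M | 0.100 M |
| remark | run made earlier; portions every 2.0 h | run made earlier; portions every 2.0 h | run made earlier; portions every 2.0 h | the portions of L follow each other after 2.0 h, the first at the start |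
| time |  |  |  | 3.0 d |

| run | time / d | E / % | J / % |
|---|---|---|---|
| Saturday's | 0.625 | 0.2 | 18.8 |
| Saturday's | 1.25 | 0 | 18.9 |
| Saturday's | 1.67 | 0 | 18.7 |
| Saturday's | 2.50 | 0.5 | 18.6 |
| Saturday's | 3.00 | 0.4 | 18.4 |
| Saturday's | 4.00 | 0.2 | 18.2 |
| Wednesday's | 0.625 | 0 | 16.7 |
| Wednesday's | 1.25 | 0 | 16.6 |
| Wednesday's | 1.67 | 0 | 16.0 |
| Wednesday's | 2.50 | 0.6 | 16.7 |
| Wednesday's | 3.00 | 0 | 17.1 |
| Wednesday's | 4.00 | 0 | 17.1 |
| Thursday's | 0.333 | 0 | 20.2 |
| Thursday's | 0.833 | 0.3 | 19.6 |
| Thursday's | 1.67 | 0 | 19.8 |
| Thursday's | 2.50 | 0.2 | 19.2 |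
| Thursday's | 4.00 | 0 | 19.3 |

(each reading ± 0.3 percentage points)

- solid, in amounts per volume of the solution: E
- the numbers in the tables scatter by 0.3 percentage points (one standard deviation)
- steps that have been proposed: Z + L <-> J; Q + L <-> D; Z -> G; J <-> X; E <-> Z
- at the start none of E is in solution
- what has only dissolved of E counts as not reacted

- part of the E that has turned into other species by 3.0 d (what has only dissolved does not count)
- amount of J at 3.0 d, in percent of the E charged
- amount of J if the flask were left three thousand times as long, in percent of the E charged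

The bench rule says that a vanished solid has reacted and that the limiting reagent then sets the yield. With 1.00 equivalents of L, it promises the flask 100% of E as J.

The rule stops at a ratio. Thursday's run had twice as much L as E, yet J read between 19.2% and 20.2% from 0.333 d to 4.00 d, a span of 12.0 times the first sampling time. So I read the plateau as the balance of Z + L <-> J, not as a shortage of L.

I therefore carry the plateau quotient, c_J/(c_Z c_L), an apparent equilibrium constant at a given c_Q. Here I take c_Z as the E charged minus J and c_L as the charge of L minus J, so whatever D, X and G hold stays lumped inside the quotient. Thursday's run has the flask's Q and L, and its last reading gives 2.65 L mol⁻¹.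

Solving the same quotient for the flask's charges, I expect c_J = 0.0179 M, which is 17.9% of E. What has merely dissolved counts as unreacted, so I put conv a little above that figure. Z -> G runs one way, so I expect J to follow Z down towards 0% in the end.

The forecast says 99.9%, 17.9% and 0.5%, and it holds that “The solid and anything dissolved from it are gone by the first sample”. We part on conv.

The flask gives 20.7%, 17.9% and 0%.

    Z + L ⇌ J (K = 3.20 L mol⁻¹, k = 12.0 L mol⁻¹ h⁻¹)
    Q + L ⇌ D (K = 1.50 L mol⁻¹, k = 0.290 L mol⁻¹ h⁻¹)
    Z → G (k = 1.50 × 10⁻⁴ h⁻¹)
    J ⇌ X (K = 0.110, k = 0.0730 h⁻¹)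
    E ⇌ Z, rate k5*(cs5 - [Z]) while solid is left; crystals form when [Z] > cs5 (solubility = 0.100 M, k = 15.0 h⁻¹)

The flask's own quotient comes to 2.66 L mol⁻¹. For the neighbour flask with 0.40 M of L, 2.65 L mol⁻¹ gives 48.2%, and that flask holds J of 47.4%. In the flask, E had dissolved by 0.0833 d, standing at 0% with Z at 88.7%, while Z and L had already made J of 10.5%. J then reached 18.0% by 1.50 d, and at 3.00 d G stood at 0.862% and Z at 79.3%.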